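I have no rate constants for this reaction. The violet bis adduct reads 29% at 3.00 min and 29% at 20.0 min, the same within the scatter. So I work from the end amounts.

| setting | violet | amber | north-west | south-east | south |
|---|---|---|---|---|---|
| starting material | 5 mM | 5 mM | 5.0 mM | 5.0 mM | 5.0 mM |
| reagent | 5.3 mM | 10 mM | 4.00 mM | 6.00 mM | 7.50 mM |
| remark | run made earlier | run made earlier |  |  |  |
| time |  |  | 40 min | 40 min | 40 min |

| run | time / min | bis adduct / % | starting material / % |
|---|---|---|---|
| violet | 3.00 | 29 | 20 |
| violet | 6.00 | 30 | 25 |
| violet | 10.0 | 31 | 26 |
| violet | 12.0 | 30 | 26 |
| violet | 15.0 | 30 | 22 |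
| violet | 20.0 | 29 | 28 |
| amber | 1.50 | 95 | 0 |
| amber | 2.50 | 93 | 2 |
| amber | 4.00 | 96 | 0 |
| amber | 8.00 | 100 | 0 |
| amber | 12.0 | 98 | 2 |
| amber | 20.0 | 96 | 2 |

(readings scatter by 1.5 percentage points)

- what was read earlier has a scatter of 1.5 percentage points, one standard deviation

- amount of bis adduct at the end, in percent of the starting material charged, for each flask in turn (north-west, south-east, south)

The bench rule says that the first equivalent of reagent makes single product and the excess above one equivalent makes bis adduct. In amber the ratio of reagent to starting material is 2.00, the rule gives 100%, and the readings run from 93% to 100%. In violet the ratio is 1.06 and the rule gives 6.00%, but from 6.00 min on the bis adduct reads 30.0% on average, more than the rule allows. South-east, at 1.20, lies below the amber ratio, so I distrust the rule's 20.0% there.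

The balance survives. Violet starting material averages 25.4% over the same readings, so single product by difference is 44.6%. The reagent taken up then reads 105% of the starting material charged, about equal to the reagent charge. I take the reagent as the limiting reagent in south-east too, so bis adduct minus starting material equals the excess.

One more relation closes the sum. I call it the split number: the square of [single product] divided by [starting material] times [bis adduct]. Violet reads 2.61. Holding it for south-east and solving the quadratic, I commit to 38.5% bis adduct.

The forecast gives 18%, 38% and 58% for north-west, south-east and south, and holds “so the mechanism hardly matters”.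

The flasks give 17.4%, 37.3% and 56.5% of bis adduct at 40 min, in the same order.

    reagent + bis adduct ⇌ triple product (K = 160 L mol⁻¹, k = 43.0 L mol⁻¹ s⁻¹)
    starting material + reagent → single product (k = 130 L mol⁻¹ s⁻¹)
    reagent + single product → bis adduct (k = 83.0 L mol⁻¹ s⁻¹)
    bis adduct → over-reaction product (k = 1.30 × 10⁻⁵ s⁻¹)

In south-east the half-life of bis adduct by conversion into over-reaction product alone is 15 h, longer than the 40 min. The end amounts of south-east give a split number of 2.68. In south, the violet split number 2.61 with 8.27% starting material and 56.5% bis adduct gives 34.9% single product, and south holds 33.5%.

The runs were generated by integration for substances that don't exist; noise was put on by code.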